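**Retrosynthetic overview**
1. The sulfates go on last. The target comes from geraldol (3,7,4'-trihydroxy-3'-methoxyflavone) by three O–S disconnections made in one operation.
2. Key move: the flavonol C3–OH/C4=O pair comes from a 3-nitro-2H-chromene by oxidative denitration. Both oxygens come from H2O2 and NO2 leaves as nitrite, so no chalcone or Algar–Flynn–Oyamada step is used.
3. The nitrochromene comes from O1–C2 (oxa-Michael) and C3–C4 (Henry) bond formation in one domino step from a salicylaldehyde and a β-nitrostyrene. C4 is therefore an aldehyde carbon, not an acetophenone carbon.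
4. Ring order: rings A and B are bought. Ring C is the only ring formed (step 1, as a 2H-pyran) and is aromatised to the 4-pyranone in step 2. Benzyl ethers mask 7-OH and 4'-OH until step 3.

Assumption: the target has no stereocentre or other stereogenic element (flat, achiral flavonol tris-O-sulfate), so "single enantiomer" needs no action. It is delivered as the free tris(hydrogen sulfate) as drawn.

**Step 1**
Reactants: 1 4-(benzyloxy)-2-hydroxybenzaldehyde; 2 (E)-1-(benzyloxy)-2-methoxy-4-(2-nitroethenyl)benzene (trans-4-benzyloxy-3-methoxy-β-nitrostyrene)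
Product: 4 (±)-7-(benzyloxy)-2-[4-(benzyloxy)-3-methoxyphenyl]-3-nitro-2H-chromene, via nitrochromanol 3 (not isolated)
Conditions: DABCO (0.5 equiv), MeCN (2 M), 50 °C
Reagents that add atoms: none
Why: Domino oxa-Michael/intramolecular Henry (nitro-aldol)/E1cB dehydration, in which the ortho-phenoxide of 1 adds reversibly to the nitroalkene, the nitronate closes onto the neighbouring aldehyde to give 3, and irreversible loss of water pulls everything to the conjugated nitrochromene 4, whose single stereocentre (C2) is deliberately racemic because step 2 makes it sp2.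

**Step 2**
Reactants: 4 (±)-7-(benzyloxy)-2-[4-(benzyloxy)-3-methoxyphenyl]-3-nitro-2H-chromene
Product: 8 7-(benzyloxy)-2-[4-(benzyloxy)-3-methoxyphenyl]-3-hydroxy-4H-chromen-4-one, via nitroepoxide 5 (not isolated), via hydroperoxyketone 6 (not isolated), via diketone 7 (not isolated)
Conditions: 30% aq H2O2 (6 equiv), 2 M NaOH (3 equiv), THF–MeOH, 0 °C to rt
Reagents that add atoms: hydrogen peroxide, OO
Why: Alkaline-peroxide oxidative denitration of a 2-aryl-3-nitrochromene assembled from known reaction types, namely Weitz–Scheffer nucleophilic epoxidation of the nitroalkene (HOO− attacks benzylic C4) to 5, opening of this α-nitroepoxide at C4 (activated by the para 7-benzyloxy group) by a second HOO− with expulsion of nitrite to 6, Kornblum–DeLaMare loss of water to 7, and enolisation through the acidic C2–H to the aromatic 3-hydroxy-4-pyranone 8, which erases the C2 stereocentre and leaves the benzyl and methyl ethers untouched.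

**Step 3**
Reactants: 8 7-(benzyloxy)-2-[4-(benzyloxy)-3-methoxyphenyl]-3-hydroxy-4H-chromen-4-one
Product: 9 3,7-dihydroxy-2-(4-hydroxy-3-methoxyphenyl)-4H-chromen-4-one (geraldol)
Conditions: H2 (1 atm), 10% Pd/C, THF–MeOH, rt
Reagents that add atoms: none
Why: Catalytic hydrogenolysis of the two aryl benzyl ethers is much faster at 1 atm than reduction of the vinylogous-ester C2=C3 bond of a flavonol, the aryl methyl ether is inert, and no stereocentre is involved.

**Step 4**
Reactants: 9 3,7-dihydroxy-2-(4-hydroxy-3-methoxyphenyl)-4H-chromen-4-one (geraldol)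
Product: 11 2-[3-methoxy-4-(sulfooxy)phenyl]-4-oxo-4H-chromene-3,7-diyl bis(hydrogen sulfate) (target CNP0382475.0), via pyridinium salt 10 (not isolated)
Conditions: SO3·pyridine (15 equiv), DMF, 60 °C; then Dowex 50WX8 (H+ form), H2O, 4 °C, freeze-dry
Reagents that add atoms: sulfur trioxide–pyridine complex, [O-]S(=O)(=O)[n+]1ccccc1
Why: Exhaustive O-sulfation with an amine–SO3 complex, where large excess and heat take the acidic 7-OH, the 4'-OH and finally the hydrogen-bonded 3-OH to full conversion without C-sulfonation, and cold strong-acid resin swaps the pyridinium ions of 10 for protons to give the achiral target.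

**Compound list**
1 | 4-(benzyloxy)-2-hydroxybenzaldehyde | O=Cc1ccc(OCc2ccccc2)cc1O | starting material
2 | (E)-1-(benzyloxy)-2-methoxy-4-(2-nitroethenyl)benzene | COc1cc(/C=C/[N+](=O)[O-])ccc1OCc1ccccc1 | starting material
3 | 7-(benzyloxy)-2-[4-(benzyloxy)-3-methoxyphenyl]-3-nitrochroman-4-ol (racemic diastereomer mixture, configuration inconsequential) | COc1cc(C2Oc3cc(OCc4ccccc4)ccc3C(O)C2[N+](=O)[O-])ccc1OCc1ccccc1 | intermediate (not isolated)
4 | (±)-7-(benzyloxy)-2-[4-(benzyloxy)-3-methoxyphenyl]-3-nitro-2H-chromene (racemic at C2) | COc1cc(C2Oc3cc(OCc4ccccc4)ccc3C=C2[N+](=O)[O-])ccc1OCc1ccccc1 | intermediate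
5 | (±)-7-(benzyloxy)-2-[4-(benzyloxy)-3-methoxyphenyl]-3,4-epoxy-3-nitrochromane (oxirane expected anti to the 2-aryl group, racemic, configuration inconsequential) | COc1cc(C2Oc3cc(OCc4ccccc4)ccc3C3OC23[N+](=O)[O-])ccc1OCc1ccccc1 | intermediate (not isolated)
6 | 7-(benzyloxy)-2-[4-(benzyloxy)-3-methoxyphenyl]-4-hydroperoxychroman-3-one (racemic, configuration inconsequential) | COc1cc(C2Oc3cc(OCc4ccccc4)ccc3C(OO)C2=O)ccc1OCc1ccccc1 | intermediate (not isolated)
7 | (±)-7-(benzyloxy)-2-[4-(benzyloxy)-3-methoxyphenyl]chromane-3,4-dione | COc1cc(C2Oc3cc(OCc4ccccc4)ccc3C(=O)C2=O)ccc1OCc1ccccc1 | intermediate (not isolated)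
8 | 7-(benzyloxy)-2-[4-(benzyloxy)-3-methoxyphenyl]-3-hydroxy-4H-chromen-4-one (achiral) | COc1cc(-c2oc3cc(OCc4ccccc4)ccc3c(=O)c2O)ccc1OCc1ccccc1 | intermediate
9 | 3,7-dihydroxy-2-(4-hydroxy-3-methoxyphenyl)-4H-chromen-4-one (geraldol, achiral) | COc1cc(-c2oc3cc(O)ccc3c(=O)c2O)ccc1O | intermediate
10 | tris(pyridinium) salt of geraldol 3,7,4'-tris-O-sulfate | COc1cc(-c2oc3cc(OS(=O)(=O)[O-])ccc3c(=O)c2OS(=O)(=O)[O-])ccc1OS(=O)(=O)[O-].c1cc[nH+]cc1.c1cc[nH+]cc1.c1cc[nH+]cc1 | intermediate (not isolated)
11 | 2-[3-methoxy-4-(sulfooxy)phenyl]-4-oxo-4H-chromene-3,7-diyl bis(hydrogen sulfate) (achiral) | COc1cc(-c2oc3cc(OS(=O)(=O)O)ccc3c(=O)c2OS(=O)(=O)O)ccc1OS(=O)(=O)O | target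

**Total step count:** 4. **Longest linear sequence:** 4.

**Three steps most likely to fail**

**Step 2 (highest risk).**
- Risk: hydroxide can compete with hydroperoxide at C4 and trigger retro-Henry/retro-oxa-Michael collapse.
- Risk: excess peroxide can cleave diketone 7 before it enolises.
- Fallback, from 4 back to the route at 8: remove the nitrogen reductively first and re-oxidise afterwards.
- Fe powder in AcOH–H2O at 80 °C reduces the conjugated nitroalkene and hydrolyses the resulting enamine/imine. This gives (±)-7-(benzyloxy)-2-[4-(benzyloxy)-3-methoxyphenyl]chroman-3-one F1.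
- Riley oxidation (SeO2, dioxane, 80 °C) of the benzylic C4 methylene next to the ketone then gives diketone 7, which tautomerises to 8.

**Step 1.**
- Risk: both partners are electron-rich, so the reversible oxa-Michael step may lie on the wrong side.
- Risk: DABCO may oligomerise 2.
- Fallback, from 1 back to the route at 8, bypassing 4: change the bond set altogether.
- Pinnick oxidation of 1 (NaClO2, NaH2PO4, 2-methyl-2-butene, t-BuOH–H2O) gives 4-(benzyloxy)-2-hydroxybenzoic acid F2.
- Carboxylate alkylation with commercial 2-bromo-1-[4-(benzyloxy)-3-methoxyphenyl]ethan-1-one (KHCO3, DMF, rt) gives 2-[4-(benzyloxy)-3-methoxyphenyl]-2-oxoethyl 4-(benzyloxy)-2-hydroxybenzoate F3.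
- LiHMDS (3.3 equiv, THF, −78 to 0 °C) triggers a Chan-type O-to-C 1,2-acyl shift through the oxirane alkoxide. This gives 1-[4-(benzyloxy)-2-hydroxyphenyl]-3-[4-(benzyloxy)-3-methoxyphenyl]-2-hydroxypropane-1,3-dione F4.
- Cyclodehydration of F4 in AcOH with catalytic H2SO4 at 60 °C gives 8.

**Step 4.**
- Risk: the hydrogen-bonded 3-OH may stay partly free, giving inseparable mixtures of ionic di- and trisulfates.
- Risk: the free acid hydrolyses autocatalytically if it is warmed or stored wet.
- Fallback, from 9 back to the route at 11: use neutral, chromatographable sulfate diesters.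
- 2,2,2-Trichloroethyl chlorosulfate (ClS(=O)(=O)OCC(Cl)(Cl)Cl, 6 equiv) with Et3N and DMAP in THF gives geraldol 3,7,4'-tris(2,2,2-trichloroethyl sulfate) F5, which is purified on silica.
- Zn dust and HCO2NH4 in MeOH at rt unmask all three esters by reductive β-elimination under neutral conditions. This gives the triammonium salt of geraldol 3,7,4'-tris-O-sulfate F6.
- The same cold H+ resin exchange and freeze-drying then gives 11.

**Further compounds**
F1 | step 2 | (±)-7-(benzyloxy)-2-[4-(benzyloxy)-3-methoxyphenyl]chroman-3-one | COc1cc(C2Oc3cc(OCc4ccccc4)ccc3CC2=O)ccc1OCc1ccccc1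
F2 | step 1 | 4-(benzyloxy)-2-hydroxybenzoic acid | O=C(O)c1ccc(OCc2ccccc2)cc1O
F3 | step 1 | 2-[4-(benzyloxy)-3-methoxyphenyl]-2-oxoethyl 4-(benzyloxy)-2-hydroxybenzoate | COc1cc(C(=O)COC(=O)c2ccc(OCc3ccccc3)cc2O)ccc1OCc1ccccc1
F4 | step 1 | 1-[4-(benzyloxy)-2-hydroxyphenyl]-3-[4-(benzyloxy)-3-methoxyphenyl]-2-hydroxypropane-1,3-dione (racemic) | COc1cc(C(=O)C(O)C(=O)c2ccc(OCc3ccccc3)cc2O)ccc1OCc1ccccc1
F5 | step 4 | geraldol 3,7,4'-tris(2,2,2-trichloroethyl sulfate) | COc1cc(-c2oc3cc(OS(=O)(=O)OCC(Cl)(Cl)Cl)ccc3c(=O)c2OS(=O)(=O)OCC(Cl)(Cl)Cl)ccc1OS(=O)(=O)OCC(Cl)(Cl)Cl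
F6 | step 4 | triammonium salt of geraldol 3,7,4'-tris-O-sulfate | COc1cc(-c2oc3cc(OS(=O)(=O)[O-])ccc3c(=O)c2OS(=O)(=O)[O-])ccc1OS(=O)(=O)[O-].[NH4+].[NH4+].[NH4+]
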